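**Retrosynthetic overview**

- The target is taken back (desilylation, then Pd-catalysed methylation of a (Z)-alkenyl chloride) to a C52 chloro-polyene. This is cut into a C21 homoallylic zinc reagent (ω-end half with the TES-protected S carbinol) and a C31 1,1-dichloroalkene (chroman half), joined by a trans-selective Negishi mono-alkylation.
- Enabling feature (prenyl units counted from the isopropylidene end): the bond links the homoallylic CH2 of unit 4 to the methyl-bearing sp2 carbon of the (E)-trisubstituted C=C of unit 5. That carbon carries only CH3 besides the chain, so it can be a CCl2 terminus whose two C–Cl bonds differ by being cis or trans to the chain.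
- C21 half: (2E,6E)-farnesol → Sharpless epoxidation → epoxy chloride → (S)-propargylic alcohol → hydrozirconation and Pd allyl–alkenyl coupling with a C6 (E)-allylic chloride.
- C31 half: (2E,6E,10E)-geranylgeraniol → Sharpless epoxidation → (S)-geranyllinalool → 9-BBN/Suzuki coupling with a 1-bromo-2-iodoarene → Pd C–O ring closure → terminal SeO2 oxidation → two-carbon homologation → dichloromethylenation.
- Rings: the benzene ring is bought with its substituents; the dihydropyran ring of the chroman is the only ring formed (step 15), before the key step.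

Key step: step 20

Remark: the given SMILES is read as S at C2 of the chroman and S at the tertiary carbinol; (2E,6E)-farnesol, (2E,6E,10E)-geranylgeraniol, 5-bromo-2-methylpent-2-ene, 4-amino-2,3-dimethylphenol and N-tert-butylethanimine are taken as purchased, isomerically pure materials.

**Route**

Step 1
Reactants: 1 (2E,6E)-farnesol
Product: 2 (2S,3S)-2,3-epoxyfarnesol
Conditions: Ti(OiPr)4 (10 mol %), L-(+)-diethyl tartrate (12 mol %), t-BuOOH (decane), 4 Å MS, CH2Cl2, −20 °C
Reagents that add atoms: tert-butyl hydroperoxide, CC(C)(C)OO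
Why: Sharpless asymmetric epoxidation acts only on the allylic-alcohol olefin, and with L-(+)-tartrate the (E)-2-en-1-ol should give the (2S,3S)-epoxide, whose C3 becomes the S tertiary carbinol of the target.

Step 2
Reactants: 2 (2S,3S)-2,3-epoxyfarnesol
Product: 3 (2R,3S)-epoxy chloride
Conditions: PPh3, CCl4, NaHCO3 (cat.), reflux
Reagents that add atoms: carbon tetrachloride, ClC(Cl)(Cl)Cl
Why: Appel chlorination of the primary alcohol under neutral conditions should leave the trisubstituted epoxide and both stereocentres untouched (the C2 descriptor changes only through the CIP ranking).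

Step 3
Reactants: 3 (2R,3S)-epoxy chloride
Product: 4 (3S,6E)-3,7,11-trimethyldodeca-6,10-dien-1-yn-3-ol
Conditions: n-BuLi (3.2 equiv), THF, −78 to −40 °C; then H2O
Reagents that add atoms: none
Why: Base-induced fragmentation of a 2,3-epoxy chloride (α-deprotonation, epoxide opening to the chlorovinyl alkoxide, loss of HCl) gives the terminal propargylic alcohol, and the C–O bond of the tertiary carbon is never broken, so the S configuration is kept.

Step 4
Reactants: 4 (S)-propargylic alcohol
Product: 5 TES ether of 4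
Conditions: Et3SiOTf, 2,6-lutidine, CH2Cl2, −78 to 0 °C
Reagents that add atoms: triethylsilyl trifluoromethanesulfonate, CC[Si](CC)(CC)OS(=O)(=O)C(F)(F)F
Why: Silyl triflate silylation is the standard way to cap a hindered tertiary alcohol, and the ether protects the carbinol from the organometallic steps that follow.

Step 5
Reactants: 6 5-bromo-2-methylpent-2-ene
Product: 7 (2E)-5-bromo-2-methylpent-2-en-1-ol
Conditions: SeO2 (0.3 equiv), t-BuOOH (70 % aq.), CH2Cl2, 0 °C to rt
Reagents that add atoms: tert-butyl hydroperoxide, CC(C)(C)OO; selenium dioxide, O=[Se]=O (catalytic oxygen carrier)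
Why: The ene/[2,3]-sigmatropic sequence of the Riley allylic oxidation attacks the (E)-methyl group of an isopropylidene unit, which sets the E geometry of the olefin of prenyl unit 4.

Step 6
Reactants: 7 (2E)-5-bromo-2-methylpent-2-en-1-ol
Product: 8 (2E)-5-bromo-1-chloro-2-methylpent-2-ene
Conditions: PPh3, CCl4, 60 °C
Reagents that add atoms: carbon tetrachloride, ClC(Cl)(Cl)Cl
Why: Appel chlorination converts primary allylic alcohols into the chlorides without allylic transposition and does not touch the alkyl bromide.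

Step 7
Reactants: 5 TES ether of the (S)-propargylic alcohol; 8 (2E)-5-bromo-1-chloro-2-methylpent-2-ene
Product: 11 C21 homoallylic bromide (TES ether), via alkenylzirconocene chloride 9 (not isolated), via alkenylzinc chloride 10 (not isolated)
Conditions: Cp2Zr(H)Cl, THF, rt; ZnCl2, THF, 0 °C; then 8, Pd(PPh3)4 (5 mol %), 0 °C to rt
Reagents that add atoms: none
Why: syn-Hydrozirconation of the terminal alkyne fixes the (E)-disubstituted olefin, and the Pd-catalysed alkenyl–allyl Negishi coupling should join the alkenylzinc to the CH2 terminus of the allyl unit with retention of the E geometry while the alkyl bromide stays inert.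

Step 8
Reactants: 12 4-amino-2,3-dimethylphenol
Product: 13 2,3-dimethyl-4-(triisopropylsilyloxy)aniline
Conditions: i-Pr3SiCl, imidazole, DMF, rt
Reagents that add atoms: chlorotri(propan-2-yl)silane, CC(C)[Si](Cl)(C(C)C)C(C)C
Why: Phenols are silylated selectively in the presence of an aniline nitrogen, and the TIPS ether is chosen to survive the basic and organometallic steps until the final fluoride treatment.

Step 9
Reactants: 13 2,3-dimethyl-4-(triisopropylsilyloxy)aniline
Product: 14 6-iodo-2,3-dimethyl-4-(triisopropylsilyloxy)aniline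
Conditions: N-iodosuccinimide, MeCN, −20 to 0 °C
Reagents that add atoms: N-iodosuccinimide, O=C1CCC(=O)N1I
Why: Electrophilic iodination should go to the only free position ortho to the amino group, the stronger donor, since the position ortho to the bulky silyloxy group is less activated and shielded.

Step 10
Reactants: 14 6-iodo-2,3-dimethyl-4-(triisopropylsilyloxy)aniline
Product: 15 (4-bromo-5-iodo-2,3-dimethylphenoxy)triisopropylsilane
Conditions: t-BuONO, CuBr2, MeCN, 0 °C to rt
Reagents that add atoms: copper dibromide, Br[Cu]Br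
Why: Non-aqueous Sandmeyer bromination replaces the amino group by bromine, giving an arene whose C–I bond (future C4a) and C–Br bond (future C8a) can be addressed one after the other.

Step 11
Reactants: 16 (2E,6E,10E)-geranylgeraniol
Product: 17 (2S,3S)-2,3-epoxygeranylgeraniol
Conditions: Ti(OiPr)4 (10 mol %), L-(+)-diethyl tartrate (12 mol %), t-BuOOH (decane), 4 Å MS, CH2Cl2, −20 °C
Reagents that add atoms: tert-butyl hydroperoxide, CC(C)(C)OO
Why: Sharpless asymmetric epoxidation epoxidises only the allylic-alcohol olefin, and L-(+)-tartrate should give the (2S,3S)-epoxide, whose C3 becomes the S-configured C2 of the chroman.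

Step 12
Reactants: 17 (2S,3S)-2,3-epoxygeranylgeraniol
Product: 18 (2R,3S)-epoxy iodide
Conditions: I2, PPh3, imidazole, Et2O/MeCN, 0 °C
Reagents that add atoms: iodine, II
Why: Appel-type iodination of the primary alcohol proceeds under neutral conditions that leave the epoxide and the three olefins intact.

Step 13
Reactants: 18 (2R,3S)-epoxy iodide
Product: 19 (S)-(6E,10E)-geranyllinalool
Conditions: Zn dust, AcOH, EtOH, 0 °C to rt
Reagents that add atoms: none
Why: Zinc insertion into the C–I bond followed by β-elimination opens the epoxide to the tertiary vinyl carbinol, and the C–O bond at the stereocentre is retained, so the carbinol is S.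

Step 14
Reactants: 19 (S)-(6E,10E)-geranyllinalool; 15 (4-bromo-5-iodo-2,3-dimethylphenoxy)triisopropylsilane
Product: 21 (3S)-aryl bromide carbinol, via B-alkyl-9-BBN adduct 20 (not isolated)
Conditions: 9-BBN, THF, 0 °C to rt; then 15, PdCl2(dppf) (5 mol %), aq. K3PO4, DMF, rt to 45 °C
Reagents that add atoms: none
Why: 9-BBN should hydroborate only the monosubstituted vinyl group, and the B-alkyl Suzuki–Miyaura coupling should take place at the C–I bond and leave the neighbouring C–Br bond for the ring closure.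

Step 15
Reactants: 21 (3S)-aryl bromide carbinol
Product: 22 (S)-γ-tocotrienol TIPS ether
Conditions: Pd(OAc)2 (5 mol %), 2-(di-tert-butylphosphanyl)-1,1'-binaphthyl (6 mol %), Cs2CO3, toluene, 80 °C
Reagents that add atoms: none
Why: Intramolecular Buchwald–Hartwig etherification closes the dihydropyran ring by aryl–oxygen reductive elimination, the tertiary alkoxide cannot undergo β-hydride elimination at the carbinol carbon, and because the C–O bond of the stereocentre is not broken C2 of the chroman is formed with S configuration.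

Step 16
Reactants: 22 (S)-γ-tocotrienol TIPS ether
Product: 23 terminal (E)-allylic alcohol
Conditions: SeO2 (0.3 equiv), t-BuOOH, salicylic acid (cat.), CH2Cl2, 0 °C; stopped at partial conversion, 22 recycled
Reagents that add atoms: tert-butyl hydroperoxide, CC(C)(C)OO; selenium dioxide, O=[Se]=O (catalytic oxygen carrier)
Why: Riley allylic oxidation prefers the (E)-methyl group of the terminal isopropylidene unit, which is the known site of attack in tocotrienol-type chains, and this fixes the E geometry of the olefin of unit 6.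

Step 17
Reactants: 23 terminal (E)-allylic alcohol
Product: 24 terminal (E)-allylic bromide
Conditions: CBr4, PPh3, CH2Cl2, −20 °C
Reagents that add atoms: carbon tetrabromide, BrC(Br)(Br)Br
Why: Appel bromination gives primary allylic bromides without allylic shift or E/Z isomerisation under neutral, cold conditions.

Step 18
Reactants: 24 terminal (E)-allylic bromide; 25 N-tert-butylethanimine
Product: 28 C29 aldehyde, via lithium aza-enolate 26 (not isolated), via N-tert-butyl imine 27 (not isolated)
Conditions: LiN(i-Pr)2, THF, −78 °C; 24, −78 to 0 °C; aq. oxalic acid, Et2O, rt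
Reagents that add atoms: water, O
Why: Metalloenamine alkylation (SN2 of the acetaldehyde aza-enolate at the primary allylic bromide) followed by mild imine hydrolysis adds the two-carbon aldehyde unit in one operation without touching the silyl ether.

Step 19
Reactants: 28 C29 aldehyde
Product: 29 C31 1,1-dichloroalkene
Conditions: PPh3, BrCCl3, MeCN, 0 °C to rt
Reagents that add atoms: bromotrichloromethane, ClC(Cl)(Cl)Br
Why: Wittig-type dichloromethylenation with the ylide Ph3P=CCl2 generated in situ converts aldehydes into 1,1-dichloroalkenes under non-basic conditions, so the enolisable aldehyde is not at risk.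

Step 20
Reactants: 11 C21 homoallylic bromide (TES ether); 29 C31 1,1-dichloroalkene
Product: 31 C52 (Z)-alkenyl chloride, via homoallylic zinc bromide 30 (not isolated)
Conditions: Zn dust, LiCl, THF, 50 °C; then 29, PdCl2(DPEphos) (5 mol %; DPEphos = bis[2-(diphenylphosphanyl)phenyl] ether), THF, rt to 50 °C
Reagents that add atoms: none
Why: Zinc inserts into the primary C–Br bond of 11 to give 30; zerovalent palladium carrying the wide-bite-angle diphosphine then adds oxidatively to the C–Cl bond of 29 that lies trans to the chain, 30 transmetalates, and reductive elimination forms the CH2–C(sp2) bond between the two halves. The closest known reaction type is the Pd-catalysed trans-selective mono-alkylation of 1,1-dichloro-1-alkenes with alkylzinc halides, a Negishi coupling. No ring is closed and no stereocentre is formed; the element created is the geometry of the chloro-olefin, controlled by the alkyl group on the neighbouring sp2 carbon, which shields the cis C–Cl bond, so the incoming chain ends up trans to the existing chain and the remaining chlorine marks the place of the later methyl group. The step needs mono- over bis-substitution and coupling faster than β-hydride elimination: the first should be secured because the remaining C–Cl bond is more hindered and more electron-rich and resists this catalyst at 50 °C, the second by fast reductive elimination from the chelate. Both silyl ethers, the other seven olefins and the aryl ether are inert to alkylzinc halides and to the catalyst, so the union can be run on the fully functionalised halves.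

Step 21
Reactants: 31 C52 (Z)-alkenyl chloride
Product: 32 bis-silyl ether of the target
Conditions: Me2Zn, Pd(P(t-Bu)3)2 (5 mol %), THF/NMP, 60 °C
Reagents that add atoms: dimethylzinc, C[Zn]C
Why: Negishi methylation with the bulky, electron-rich phosphine catalyst should activate the hindered alkenyl C–Cl bond and replace chlorine by methyl with retention, completing the (E)-trisubstituted olefin of unit 5.

Step 22
Reactants: 32 bis-silyl ether of the target
Product: 33 target (CNP0323443.2)
Conditions: Bu4NF, THF, 0 °C to rt (argon); then H2O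
Reagents that add atoms: none
Why: Fluoride cleaves the aryl TIPS ether and the tertiary TES ether in one operation under non-acidic conditions, which avoids ionisation of the tertiary allylic alcohol and leaves both stereocentres and all olefin geometries unchanged.

**Compound list**

1 | (2E,6E)-farnesol | CC(C)=CCC/C(C)=C/CC/C(C)=C/CO | starting material
2 | [(2S,3S)-3-[(3E)-4,8-dimethylnona-3,7-dien-1-yl]-3-methyloxiran-2-yl]methanol | CC(C)=CCC/C(C)=C/CC[C@]1(C)O[C@H]1CO | intermediate
3 | (2R,3S)-2-(chloromethyl)-3-[(3E)-4,8-dimethylnona-3,7-dien-1-yl]-3-methyloxirane | CC(C)=CCC/C(C)=C/CC[C@]1(C)O[C@H]1CCl | intermediate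
4 | (3S,6E)-3,7,11-trimethyldodeca-6,10-dien-1-yn-3-ol | CC(C)=CCC/C(C)=C/CC[C@](C)(O)C#C | intermediate
5 | triethyl{[(3S,6E)-3,7,11-trimethyldodeca-6,10-dien-1-yn-3-yl]oxy}silane | CC(C)=CCC/C(C)=C/CC[C@](C)(O[Si](CC)(CC)CC)C#C | intermediate
6 | 5-bromo-2-methylpent-2-ene | CC(C)=CCCBr | starting material
7 | (2E)-5-bromo-2-methylpent-2-en-1-ol | OC/C(C)=C/CCBr | intermediate
8 | (2E)-5-bromo-1-chloro-2-methylpent-2-ene | ClC/C(C)=C/CCBr | intermediate
9 | chlorobis(cyclopentadienyl)[(1E,3S,6E)-3,7,11-trimethyl-3-(triethylsilyloxy)dodeca-1,6,10-trien-1-yl]zirconium | CC(C)=CCC/C(C)=C/CC[C@](C)(O[Si](CC)(CC)CC)/C=C/[Zr](Cl)(C1C=CC=C1)C1C=CC=C1 | intermediate (not isolated)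
10 | chloro[(1E,3S,6E)-3,7,11-trimethyl-3-(triethylsilyloxy)dodeca-1,6,10-trien-1-yl]zinc | CC(C)=CCC/C(C)=C/CC[C@](C)(O[Si](CC)(CC)CC)/C=C/[Zn]Cl | intermediate (not isolated)
11 | triethyl{[(3E,6E,8S,11E)-1-bromo-4,8,12,16-tetramethylheptadeca-3,6,11,15-tetraen-8-yl]oxy}silane | CC(C)=CCC/C(C)=C/CC[C@](C)(O[Si](CC)(CC)CC)/C=C/C/C(C)=C/CCBr | intermediate
12 | 4-amino-2,3-dimethylphenol | Cc1c(C)c(N)ccc1O | starting material
13 | 2,3-dimethyl-4-[(triisopropylsilyl)oxy]aniline | CC(C)[Si](Oc1ccc(N)c(C)c1C)(C(C)C)C(C)C | intermediate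
14 | 6-iodo-2,3-dimethyl-4-[(triisopropylsilyl)oxy]aniline | CC(C)[Si](Oc1cc(I)c(N)c(C)c1C)(C(C)C)C(C)C | intermediate
15 | (4-bromo-5-iodo-2,3-dimethylphenoxy)triisopropylsilane | CC(C)[Si](Oc1cc(I)c(Br)c(C)c1C)(C(C)C)C(C)C | intermediate
16 | (2E,6E,10E)-geranylgeraniol | CC(C)=CCC/C(C)=C/CC/C(C)=C/CC/C(C)=C/CO | starting material
17 | [(2S,3S)-3-methyl-3-[(3E,7E)-4,8,12-trimethyltrideca-3,7,11-trien-1-yl]oxiran-2-yl]methanol | CC(C)=CCC/C(C)=C/CC/C(C)=C/CC[C@]1(C)O[C@H]1CO | intermediate
18 | (2R,3S)-2-(iodomethyl)-3-methyl-3-[(3E,7E)-4,8,12-trimethyltrideca-3,7,11-trien-1-yl]oxirane | CC(C)=CCC/C(C)=C/CC/C(C)=C/CC[C@]1(C)O[C@H]1CI | intermediate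
19 | (3S,6E,10E)-3,7,11,15-tetramethylhexadeca-1,6,10,14-tetraen-3-ol | CC(C)=CCC/C(C)=C/CC/C(C)=C/CC[C@](C)(O)C=C | intermediate
20 | (3R,6E,10E)-1-(9-borabicyclo[3.3.1]nonan-9-yl)-3,7,11,15-tetramethylhexadeca-6,10,14-trien-3-ol (same spatial arrangement as 19; descriptor changes by CIP ranking) | CC(C)=CCC/C(C)=C/CC/C(C)=C/CC[C@](C)(O)CCB1C2CCCC1CCC2 | intermediate (not isolated)
21 | (3S,6E,10E)-1-[2-bromo-3,4-dimethyl-5-(triisopropylsilyloxy)phenyl]-3,7,11,15-tetramethylhexadeca-6,10,14-trien-3-ol | CC(C)=CCC/C(C)=C/CC/C(C)=C/CC[C@](C)(O)CCc1cc(O[Si](C(C)C)(C(C)C)C(C)C)c(C)c(C)c1Br | intermediate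
22 | triisopropyl{[(2S)-2,7,8-trimethyl-2-[(3E,7E)-4,8,12-trimethyltrideca-3,7,11-trien-1-yl]chroman-6-yl]oxy}silane | CC(C)=CCC/C(C)=C/CC/C(C)=C/CC[C@@]1(C)CCc2cc(O[Si](C(C)C)(C(C)C)C(C)C)c(C)c(C)c2O1 | intermediate
23 | (2E,6E,10E)-2,6,10-trimethyl-13-[(2S)-2,7,8-trimethyl-6-(triisopropylsilyloxy)chroman-2-yl]trideca-2,6,10-trien-1-ol | OC/C(C)=C/CC/C(C)=C/CC/C(C)=C/CC[C@@]1(C)CCc2cc(O[Si](C(C)C)(C(C)C)C(C)C)c(C)c(C)c2O1 | intermediate
24 | {[(2S)-2-[(3E,7E,11E)-13-bromo-4,8,12-trimethyltrideca-3,7,11-trien-1-yl]-2,7,8-trimethylchroman-6-yl]oxy}triisopropylsilane | BrC/C(C)=C/CC/C(C)=C/CC/C(C)=C/CC[C@@]1(C)CCc2cc(O[Si](C(C)C)(C(C)C)C(C)C)c(C)c(C)c2O1 | intermediate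
25 | N-tert-butylethanimine | CC=NC(C)(C)C | starting material
26 | lithium N-tert-butyl-N-ethenylamide | [Li]N(C=C)C(C)(C)C | intermediate (not isolated)
27 | N-tert-butyl imine of aldehyde 28 | CC(C)(C)N=CCC/C(C)=C/CC/C(C)=C/CC/C(C)=C/CC[C@@]1(C)CCc2cc(O[Si](C(C)C)(C(C)C)C(C)C)c(C)c(C)c2O1 | intermediate (not isolated)
28 | (4E,8E,12E)-4,8,12-trimethyl-15-[(2S)-2,7,8-trimethyl-6-(triisopropylsilyloxy)chroman-2-yl]pentadeca-4,8,12-trienal | O=CCC/C(C)=C/CC/C(C)=C/CC/C(C)=C/CC[C@@]1(C)CCc2cc(O[Si](C(C)C)(C(C)C)C(C)C)c(C)c(C)c2O1 | intermediate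
29 | {[(2S)-2-[(3E,7E,11E)-16,16-dichloro-4,8,12-trimethylhexadeca-3,7,11,15-tetraen-1-yl]-2,7,8-trimethylchroman-6-yl]oxy}triisopropylsilane | ClC(Cl)=CCC/C(C)=C/CC/C(C)=C/CC/C(C)=C/CC[C@@]1(C)CCc2cc(O[Si](C(C)C)(C(C)C)C(C)C)c(C)c(C)c2O1 | intermediate
30 | bromo[(3E,6E,8S,11E)-4,8,12,16-tetramethyl-8-(triethylsilyloxy)heptadeca-3,6,11,15-tetraen-1-yl]zinc | CC(C)=CCC/C(C)=C/CC[C@](C)(O[Si](CC)(CC)CC)/C=C/C/C(C)=C/CC[Zn]Br | intermediate (not isolated)
31 | {[(2S)-2-[(3E,7E,11E,15Z,19E,22E,24S,27E)-16-chloro-4,8,12,20,24,28,32-heptamethyl-24-(triethylsilyloxy)tritriaconta-3,7,11,15,19,22,27,31-octaen-1-yl]-2,7,8-trimethylchroman-6-yl]oxy}triisopropylsilane | CC(C)=CCC/C(C)=C/CC[C@](C)(O[Si](CC)(CC)CC)/C=C/C/C(C)=C/CC/C(Cl)=C/CC/C(C)=C/CC/C(C)=C/CC/C(C)=C/CC[C@@]1(C)CCc2cc(O[Si](C(C)C)(C(C)C)C(C)C)c(C)c(C)c2O1 | intermediate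
32 | {[(2S)-2-[(3E,7E,11E,15E,19E,22E,24S,27E)-4,8,12,16,20,24,28,32-octamethyl-24-(triethylsilyloxy)tritriaconta-3,7,11,15,19,22,27,31-octaen-1-yl]-2,7,8-trimethylchroman-6-yl]oxy}triisopropylsilane | CC(C)=CCC/C(C)=C/CC[C@](C)(O[Si](CC)(CC)CC)/C=C/C/C(C)=C/CC/C(C)=C/CC/C(C)=C/CC/C(C)=C/CC/C(C)=C/CC[C@@]1(C)CCc2cc(O[Si](C(C)C)(C(C)C)C(C)C)c(C)c(C)c2O1 | intermediate
33 | (2S)-2-[(3E,7E,11E,15E,19E,22E,24S,27E)-24-hydroxy-4,8,12,16,20,24,28,32-octamethyltritriaconta-3,7,11,15,19,22,27,31-octaen-1-yl]-2,7,8-trimethylchroman-6-ol | CC(C)=CCC/C(C)=C/CC[C@](C)(O)/C=C/C/C(C)=C/CC/C(C)=C/CC/C(C)=C/CC/C(C)=C/CC/C(C)=C/CC[C@@]1(C)CCc2cc(O)c(C)c(C)c2O1 | target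

**Step count and risks**

Total step count: 22. Longest linear sequence: 12 steps (steps 11–22 from geranylgeraniol; equally steps 8–10 and 14–22 from 4-amino-2,3-dimethylphenol).

Steps most likely to fail:

Step 20 (key step). What may go wrong: over-reaction at the second C–Cl bond, erosion of the trans preference in the oxidative addition, or β-hydride elimination of the alkylpalladium intermediate. The fallback sets out from aldehyde 28 and bromide 11 and returns at 32; it fixes the olefin geometry before the union. Aldehyde 28 would be taken by Corey–Fuchs dibromomethylenation (CBr4, PPh3) to the 1,1-dibromoalkene F1, then with n-BuLi and MeI to the methyl alkyne F2. Hydrozirconation with excess Cp2Zr(H)Cl (zirconium settling on the methyl-bearing carbon) and iodination would give the (E)-2-iodo-2-alkene F3. Stereoretentive Negishi coupling of F3 with zinc reagent 30 (Pd(PPh3)4, THF) would then give 32 directly, so that step 21 is not needed.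

Step 15. What may go wrong: slow oxidative addition at the doubly ortho-substituted, electron-rich C–Br bond, so that protodebromination competes with ring closure. The fallback sets out from farnesol 1 and returns at 22; the chroman is made first and the chain is attached by sulfone alkylation.
- Chain part: 1 would be converted with PBr3 into (2E,6E)-farnesyl bromide F4 and with PhSO2Na into (2E,6E)-farnesyl phenyl sulfone F5.
- Chroman part: racemic methyl 6-hydroxy-2,7,8-trimethylchroman-2-carboxylate F6 would be made from 2,3-dimethylhydroquinone, paraformaldehyde and methyl methacrylate by hetero-Diels–Alder reaction of the ortho-quinone methide. It would be silylated to the TIPS ether F7, reduced with LiAlH4 to the racemic chroman-2-methanol F8 and resolved by preparative chromatography on a chiral phase to the (R)-alcohol F9.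
- Union: the triflate F10 of F9 would alkylate lithiated F5 to give the sulfone F11, and reductive desulfonylation (PdCl2(dppp), LiBHEt3) would give 22.

Step 16. What may go wrong: competing oxidation at internal allylic methylene groups and over-oxidation to the enal. The fallback sets out from 22 and returns at 28, replacing steps 16–18. The terminal olefin would be singled out by bromohydrin formation in aqueous THF (N-bromosuccinimide), giving the terminal bromohydrin F12, which K2CO3 would close to the terminal epoxide F13. Isomerisation with Al(Oi-Pr)3 would give the secondary allylic alcohol with an exo-methylene group F14. Johnson–Claisen rearrangement with triethyl orthoacetate would give the (E)-γ,δ-unsaturated ethyl ester F15, and i-Bu2AlH at −78 °C would give 28.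

Further compounds
F1 | step 20 | {[(2S)-2-[(3E,7E,11E)-16,16-dibromo-4,8,12-trimethylhexadeca-3,7,11,15-tetraen-1-yl]-2,7,8-trimethylchroman-6-yl]oxy}triisopropylsilane | BrC(Br)=CCC/C(C)=C/CC/C(C)=C/CC/C(C)=C/CC[C@@]1(C)CCc2cc(O[Si](C(C)C)(C(C)C)C(C)C)c(C)c(C)c2O1
F2 | step 20 | {[(2S)-2-[(3E,7E,11E)-4,8,12-trimethylheptadeca-3,7,11-trien-15-yn-1-yl]-2,7,8-trimethylchroman-6-yl]oxy}triisopropylsilane | CC#CCC/C(C)=C/CC/C(C)=C/CC/C(C)=C/CC[C@@]1(C)CCc2cc(O[Si](C(C)C)(C(C)C)C(C)C)c(C)c(C)c2O1
F3 | step 20 | {[(2S)-2-[(3E,7E,11E,15E)-16-iodo-4,8,12-trimethylheptadeca-3,7,11,15-tetraen-1-yl]-2,7,8-trimethylchroman-6-yl]oxy}triisopropylsilane | I/C(C)=C/CC/C(C)=C/CC/C(C)=C/CC/C(C)=C/CC[C@@]1(C)CCc2cc(O[Si](C(C)C)(C(C)C)C(C)C)c(C)c(C)c2O1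
F4 | step 15 | (2E,6E)-farnesyl bromide | CC(C)=CCC/C(C)=C/CC/C(C)=C/CBr
F5 | step 15 | (2E,6E)-farnesyl phenyl sulfone | CC(C)=CCC/C(C)=C/CC/C(C)=C/CS(=O)(=O)c1ccccc1
F6 | step 15 | racemic methyl 6-hydroxy-2,7,8-trimethylchroman-2-carboxylate | COC(=O)C1(C)CCc2cc(O)c(C)c(C)c2O1
F7 | step 15 | racemic methyl 2,7,8-trimethyl-6-(triisopropylsilyloxy)chroman-2-carboxylate | COC(=O)C1(C)CCc2cc(O[Si](C(C)C)(C(C)C)C(C)C)c(C)c(C)c2O1
F8 | step 15 | racemic [2,7,8-trimethyl-6-(triisopropylsilyloxy)chroman-2-yl]methanol | OCC1(C)CCc2cc(O[Si](C(C)C)(C(C)C)C(C)C)c(C)c(C)c2O1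
F9 | step 15 | [(2R)-2,7,8-trimethyl-6-(triisopropylsilyloxy)chroman-2-yl]methanol | OC[C@@]1(C)CCc2cc(O[Si](C(C)C)(C(C)C)C(C)C)c(C)c(C)c2O1
F10 | step 15 | [(2R)-2,7,8-trimethyl-6-(triisopropylsilyloxy)chroman-2-yl]methyl trifluoromethanesulfonate | O=S(=O)(OC[C@@]1(C)CCc2cc(O[Si](C(C)C)(C(C)C)C(C)C)c(C)c(C)c2O1)C(F)(F)F
F11 | step 15 | sulfone adduct of F5 and F10 (both epimers at the sulfonyl-bearing carbon) | CC(C)=CCC/C(C)=C/CC/C(C)=C/C(C[C@@]1(C)CCc2cc(O[Si](C(C)C)(C(C)C)C(C)C)c(C)c(C)c2O1)S(=O)(=O)c1ccccc1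
F12 | step 16 | terminal bromohydrin of 22 (both epimers at the bromine-bearing carbon) | CC(C)(O)C(Br)CC/C(C)=C/CC/C(C)=C/CC[C@@]1(C)CCc2cc(O[Si](C(C)C)(C(C)C)C(C)C)c(C)c(C)c2O1
F13 | step 16 | terminal epoxide of 22 (both epimers at the epoxide CH) | CC1(C)OC1CC/C(C)=C/CC/C(C)=C/CC[C@@]2(C)CCc3cc(O[Si](C(C)C)(C(C)C)C(C)C)c(C)c(C)c3O2
F14 | step 16 | secondary allylic alcohol with terminal exo-methylene group (both epimers at the carbinol) | C=C(C)C(O)CC/C(C)=C/CC/C(C)=C/CC[C@@]1(C)CCc2cc(O[Si](C(C)C)(C(C)C)C(C)C)c(C)c(C)c2O1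
F15 | step 16 | ethyl (4E,8E,12E)-4,8,12-trimethyl-15-[(2S)-2,7,8-trimethyl-6-(triisopropylsilyloxy)chroman-2-yl]pentadeca-4,8,12-trienoate | CCOC(=O)CC/C(C)=C/CC/C(C)=C/CC/C(C)=C/CC[C@@]1(C)CCc2cc(O[Si](C(C)C)(C(C)C)C(C)C)c(C)c(C)c2O1
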